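**Retrosynthetic overview**
- The ten-membered carbocycle is closed last, by ring-closing metathesis at C4=C5 between a C6 vinyl group and a C3 isopropenyl group (this has not been run; the route is designed from known reaction types).
- The 6,12-γ-lactone comes from an acyclic methyl 2-methylidene ester once the C6 hydroxyl is unmasked; the C8 ester is installed beforehand by Steglich acylation.
- The convergent union is the C7–C8 bond: indium Barbier allylation of a β,γ-epoxy aldehyde (C8–C10, C14, C1–C4, C15) with a (Z)-2-(bromomethyl)enoate (C5–C7, C11–C13).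
- The aldehyde comes from a temporary δ-lactone: Brown allylation of methacrolein, acylation with an itaconic half-amide, RCM to a dihydropyranone, nucleophilic epoxidation trans to the isopropenyl group, reductive opening.
- Ring order: δ-lactone (temporary) → epoxide → δ-lactone opened → γ-lactone → ten-membered ring.

Assumption: germacrane locants (C1–C15; C12 lactone carbonyl, C13 exocyclic methylene, C14 the CH2OH carbon) are used to point at atoms; TBS = tert-butyldimethylsilyl, Ipc = isopinocampheyl.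

**Route**

Step 1
Reactants: 1 methacrolein
Product: 3 (3S)-2-methylhexa-1,5-dien-3-ol, via diisopinocampheylborinate ester 2 (not isolated)
Conditions: (−)-Ipc2B(allyl) (from (+)-α-pinene), Et2O, −78 °C; then NaOH, 30% H2O2, 0 °C → rt
Reagents that add atoms: (−)-B-allyldiisopinocampheylborane, C=CCB([C@@H]1C[C@@H]2C[C@H]([C@H]1C)C2(C)C)[C@@H]1C[C@@H]2C[C@H]([C@H]1C)C2(C)C
Why: Brown asymmetric allylboration through a closed chair transition state delivers allyl to the Si face of the enal and sets C3 as S (the isopropenyl group ranks like phenyl in the benzaldehyde precedent).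

Step 2
Reactants: 4 itaconic anhydride
Product: 5 4-[methoxy(methyl)amino]-2-methylidene-4-oxobutanoic acid
Conditions: MeNHOMe·HCl, pyridine, CH2Cl2, 0 °C
Reagents that add atoms: N,O-dimethylhydroxylamine hydrochloride, CNOC.Cl
Why: Aminolysis of the anhydride occurs at the non-conjugated, more electrophilic carbonyl, giving the half Weinreb amide with the conjugated acid free (anhydride ring opening).

Step 3
Reactants: 3 (3S)-2-methylhexa-1,5-dien-3-ol; 5 4-[methoxy(methyl)amino]-2-methylidene-4-oxobutanoic acid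
Product: 6 (3S)-2-methylhexa-1,5-dien-3-yl 4-[methoxy(methyl)amino]-2-methylidene-4-oxobutanoate
Conditions: DCC, DMAP (cat.), CH2Cl2, 0 °C → rt
Reagents that add atoms: none
Why: Steglich esterification acylates the secondary allylic alcohol without touching the stereocentre, and the Weinreb amide is inert.

Step 4
Reactants: 6 (3S)-2-methylhexa-1,5-dien-3-yl 4-[methoxy(methyl)amino]-2-methylidene-4-oxobutanoate
Product: 7 N-methoxy-N-methyl-2-[(6S)-2-oxo-6-(prop-1-en-2-yl)-5,6-dihydro-2H-pyran-3-yl]acetamide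
Conditions: Grubbs II (5 mol%), CH2Cl2 (0.01 M), 40 °C
Reagents that add atoms: none
Why: Ring-closing metathesis between the terminal vinyl group and the 2-substituted acrylate gives the six-membered unsaturated lactone, whose ring forces C14 and C2 cis across C10=C1; the isopropenyl group could only close a four-membered ring and stays.

Step 5
Reactants: 7 N-methoxy-N-methyl-2-[(6S)-2-oxo-6-(prop-1-en-2-yl)-5,6-dihydro-2H-pyran-3-yl]acetamide
Product: 8 N-methoxy-N-methyl-2-[(1R,4S,6R)-2-oxo-4-(prop-1-en-2-yl)-3,7-dioxabicyclo[4.1.0]heptan-1-yl]acetamide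
Conditions: t-BuOOH, n-BuLi, THF, −78 → 0 °C
Reagents that add atoms: tert-butyl hydroperoxide, CC(C)(C)OO
Why: Weitz–Scheffer-type nucleophilic epoxidation: the peroxide anion adds axially to the β-carbon anti to the pseudo-equatorial isopropenyl group and the enolate closes on the same face, so the epoxide (C1 R, C10) is trans to the C3 substituent; the electron-rich isopropenyl group is untouched.

Step 6
Reactants: 8 N-methoxy-N-methyl-2-[(1R,4S,6R)-2-oxo-4-(prop-1-en-2-yl)-3,7-dioxabicyclo[4.1.0]heptan-1-yl]acetamide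
Product: 9 2-[(2S,3R)-2-(hydroxymethyl)-3-[(2S)-2-hydroxy-3-methylbut-3-en-1-yl]oxiran-2-yl]-N-methoxy-N-methylacetamide
Conditions: NaBH4, EtOH, 0 °C → rt
Reagents that add atoms: none
Why: The α-oxygen-activated lactone is reduced by borohydride to the 2,3-epoxy alcohol (C14–OH) and the free C3–OH, while the Weinreb amide and the epoxide are not reduced (chemoselective ester reduction).

Step 7
Reactants: 9 2-[(2S,3R)-2-(hydroxymethyl)-3-[(2S)-2-hydroxy-3-methylbut-3-en-1-yl]oxiran-2-yl]-N-methoxy-N-methylacetamide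
Product: 10 2-[(2S,3R)-2-{[(tert-butyldimethylsilyl)oxy]methyl}-3-{(2S)-2-[(tert-butyldimethylsilyl)oxy]-3-methylbut-3-en-1-yl}oxiran-2-yl]-N-methoxy-N-methylacetamide
Conditions: TBSCl, imidazole, DMF, rt
Reagents that add atoms: tert-butyldimethylsilyl chloride, CC(C)(C)[Si](C)(C)Cl
Why: Both hydroxyls are free in the target, so one silyl group serves for both (silyl ether protection under non-acidic conditions that spare the epoxide).

Step 8
Reactants: 10 2-[(2S,3R)-2-{[(tert-butyldimethylsilyl)oxy]methyl}-3-{(2S)-2-[(tert-butyldimethylsilyl)oxy]-3-methylbut-3-en-1-yl}oxiran-2-yl]-N-methoxy-N-methylacetamide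
Product: 11 2-[(2S,3R)-2-{[(tert-butyldimethylsilyl)oxy]methyl}-3-{(2S)-2-[(tert-butyldimethylsilyl)oxy]-3-methylbut-3-en-1-yl}oxiran-2-yl]acetaldehyde
Conditions: DIBAL-H, THF, −78 °C; aq. Rochelle salt; used crude
Reagents that add atoms: none
Why: Weinreb amide reduction stops at the chelated tetrahedral intermediate, which releases the C8 aldehyde only on neutral work-up, so the base-sensitive β,γ-epoxy aldehyde never sees base.

Step 9
Reactants: 12 (2R)-but-3-ene-1,2-diol
Product: 13 (2R)-1,2-bis[(tert-butyldimethylsilyl)oxy]but-3-ene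
Conditions: TBSCl, imidazole, DMF, rt
Reagents that add atoms: tert-butyldimethylsilyl chloride, CC(C)(C)[Si](C)(C)Cl
Why: Exhaustive silylation of the chiral-pool diol, which supplies C6 (R) with its vinyl group (silyl ether protection).

Step 10
Reactants: 13 (2R)-1,2-bis[(tert-butyldimethylsilyl)oxy]but-3-ene
Product: 14 (2R)-2-[(tert-butyldimethylsilyl)oxy]but-3-en-1-ol
Conditions: HF·pyridine, pyridine, THF, 0 °C
Reagents that add atoms: none
Why: Buffered HF cleaves the unhindered primary silyl ether much faster than the secondary one, and does so without the base that would cause silyl migration (selective desilylation).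

Step 11
Reactants: 14 (2R)-2-[(tert-butyldimethylsilyl)oxy]but-3-en-1-ol
Product: 15 (2R)-2-[(tert-butyldimethylsilyl)oxy]but-3-enal
Conditions: Dess–Martin periodinane, CH2Cl2, 0 °C; used crude
Reagents that add atoms: none
Why: Dess–Martin oxidation is base-free, so the α-silyloxy β,γ-unsaturated aldehyde is neither racemised nor isomerised into conjugation.

Step 12
Reactants: 15 (2R)-2-[(tert-butyldimethylsilyl)oxy]but-3-enal; 16 methyl propiolate
Product: 18 methyl (3RS,4R)-4-[(tert-butyldimethylsilyl)oxy]-3-hydroxy-2-methylidenehex-5-enoate, via methyl 2-(diisobutylalumanyl)prop-2-enoate 17 (not isolated)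
Conditions: DIBAL-H, NMO, THF, 0 °C (16 → 17); then 15, 0 °C → rt
Reagents that add atoms: none
Why: Vinylalumination (hydroalumination of the ynoate, then 1,2-addition) gives the Morita–Baylis–Hillman-type adduct without the amine base and long reaction time of the classical protocol; the new carbinol centre is destroyed in step 13, so its configuration is irrelevant.

Step 13
Reactants: 18 methyl (3RS,4R)-4-[(tert-butyldimethylsilyl)oxy]-3-hydroxy-2-methylidenehex-5-enoate
Product: 19 methyl (2Z,4R)-2-(bromomethyl)-4-[(tert-butyldimethylsilyl)oxy]hexa-2,5-dienoate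
Conditions: NBS, Me2S, CH2Cl2, 0 °C → rt
Reagents that add atoms: N-bromosuccinimide, O=C1CCC(=O)N1Br
Why: Corey–Kim-type activation followed by SN2′ attack of bromide gives the thermodynamically preferred trisubstituted enoate with C6 cis to CH2Br (Z), the geometry needed for a syn-selective allylation.

Step 14
Reactants: 11 2-[(2S,3R)-2-{[(tert-butyldimethylsilyl)oxy]methyl}-3-{(2S)-2-[(tert-butyldimethylsilyl)oxy]-3-methylbut-3-en-1-yl}oxiran-2-yl]acetaldehyde; 19 methyl (2Z,4R)-2-(bromomethyl)-4-[(tert-butyldimethylsilyl)oxy]hexa-2,5-dienoate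
Product: 20 methyl (3R,4R)-3-{(1R)-1-[(tert-butyldimethylsilyl)oxy]prop-2-en-1-yl}-4-hydroxy-2-methylidene-5-[(2S,3R)-2-{[(tert-butyldimethylsilyl)oxy]methyl}-3-{(2S)-2-[(tert-butyldimethylsilyl)oxy]-3-methylbut-3-en-1-yl}oxiran-2-yl]pentanoate
Conditions: In powder, THF/H2O (3:1), rt
Reagents that add atoms: none
Why: Indium Barbier allylation through a closed chair transition state: the Z-type allylmetal gives the 7,8-syn adduct, and C7 is attacked anti to the bulky OTBS group in the allylic-strain-minimised conformer (H6 in the olefin plane), which sets 7R and 8R from the preset 6R.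

Step 15
Reactants: 20 methyl (3R,4R)-3-{(1R)-1-[(tert-butyldimethylsilyl)oxy]prop-2-en-1-yl}-4-hydroxy-2-methylidene-5-[(2S,3R)-2-{[(tert-butyldimethylsilyl)oxy]methyl}-3-{(2S)-2-[(tert-butyldimethylsilyl)oxy]-3-methylbut-3-en-1-yl}oxiran-2-yl]pentanoate; 21 (2R)-2-methylbutanoic acid
Product: 22 methyl (3R,4R)-3-{(1R)-1-[(tert-butyldimethylsilyl)oxy]prop-2-en-1-yl}-2-methylidene-4-{[(2R)-2-methylbutanoyl]oxy}-5-[(2S,3R)-2-{[(tert-butyldimethylsilyl)oxy]methyl}-3-{(2S)-2-[(tert-butyldimethylsilyl)oxy]-3-methylbut-3-en-1-yl}oxiran-2-yl]pentanoate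
Conditions: DCC, DMAP (cat.), CH2Cl2, 0 °C → rt
Reagents that add atoms: none
Why: Steglich esterification of the only free hydroxyl (C8) with retention at C8, run cold with catalytic DMAP so the α-stereocentre of the acid is not epimerised.

Step 16
Reactants: 22 methyl (3R,4R)-3-{(1R)-1-[(tert-butyldimethylsilyl)oxy]prop-2-en-1-yl}-2-methylidene-4-{[(2R)-2-methylbutanoyl]oxy}-5-[(2S,3R)-2-{[(tert-butyldimethylsilyl)oxy]methyl}-3-{(2S)-2-[(tert-butyldimethylsilyl)oxy]-3-methylbut-3-en-1-yl}oxiran-2-yl]pentanoate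
Product: 24 (1R)-1-[(2R,3R)-2-ethenyl-4-methylidene-5-oxooxolan-3-yl]-2-[(2S,3R)-2-(hydroxymethyl)-3-[(2S)-2-hydroxy-3-methylbut-3-en-1-yl]oxiran-2-yl]ethyl (2R)-2-methylbutanoate, via triol methyl ester 23 (not isolated)
Conditions: TBAF, AcOH (1:1), THF, 0 → 40 °C
Reagents that add atoms: none
Why: Buffered fluoride removes all three TBS groups, and the freed 6-OH, the only hydroxyl γ to C12, closes the trans-fused α-methylene-γ-butyrolactone by 5-exo-trig transesterification without touching a stereocentre.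

Step 17
Reactants: 24 (1R)-1-[(2R,3R)-2-ethenyl-4-methylidene-5-oxooxolan-3-yl]-2-[(2S,3R)-2-(hydroxymethyl)-3-[(2S)-2-hydroxy-3-methylbut-3-en-1-yl]oxiran-2-yl]ethyl (2R)-2-methylbutanoate
Product: 25 CNP0356520.1, (1R,3S,6R,7R,8R,10S)-1,10-epoxy-3,14-dihydroxy-8-[(2R)-2-methylbutanoyloxy]germacra-4Z,11(13)-dien-12,6-olide
Conditions: Grubbs II (15 mol%), 1,4-benzoquinone (cat.), toluene (1 mM), 80 °C
Reagents that add atoms: none
Why: Ring-closing metathesis: ruthenium loads on the monosubstituted C5 vinyl group and closes onto the isopropenyl group next to the free allylic 3-OH at high dilution, the ten-membered ring being expected to take the trisubstituted olefin as the ring-cis (4Z) isomer, while the electron-poor exocyclic methylene could only form a four-membered ring and is not engaged.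

**Compound list**
1 | methacrolein | CC(=C)C=O | starting material
2 | (3S)-2-methylhexa-1,5-dien-3-yl diisopinocampheylborinate | C=C(C)[C@@H](OB([C@@H]1C[C@@H]2C[C@H]([C@H]1C)C2(C)C)[C@@H]1C[C@@H]2C[C@H]([C@H]1C)C2(C)C)CC=C | intermediate
3 | (3S)-2-methylhexa-1,5-dien-3-ol | C=C(C)[C@@H](O)CC=C | intermediate
4 | itaconic anhydride | C=C1CC(=O)OC1=O | starting material
5 | 4-[methoxy(methyl)amino]-2-methylidene-4-oxobutanoic acid | C=C(CC(=O)N(C)OC)C(=O)O | intermediate
6 | (3S)-2-methylhexa-1,5-dien-3-yl 4-[methoxy(methyl)amino]-2-methylidene-4-oxobutanoate | C=C(C)[C@@H](OC(=O)C(=C)CC(=O)N(C)OC)CC=C | intermediate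
7 | N-methoxy-N-methyl-2-[(6S)-2-oxo-6-(prop-1-en-2-yl)-5,6-dihydro-2H-pyran-3-yl]acetamide | C=C(C)[C@@H]1CC=C(CC(=O)N(C)OC)C(=O)O1 | intermediate
8 | N-methoxy-N-methyl-2-[(1R,4S,6R)-2-oxo-4-(prop-1-en-2-yl)-3,7-dioxabicyclo[4.1.0]heptan-1-yl]acetamide (epoxide trans to isopropenyl) | C=C(C)[C@@H]1C[C@H]2O[C@@]2(CC(=O)N(C)OC)C(=O)O1 | intermediate
9 | 2-[(2S,3R)-2-(hydroxymethyl)-3-[(2S)-2-hydroxy-3-methylbut-3-en-1-yl]oxiran-2-yl]-N-methoxy-N-methylacetamide | C=C(C)[C@@H](O)C[C@H]1O[C@]1(CO)CC(=O)N(C)OC | intermediate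
10 | bis-TBS ether of 9 (C3–OTBS, C14–OTBS) | C=C(C)[C@@H](O[Si](C)(C)C(C)(C)C)C[C@H]1O[C@]1(CO[Si](C)(C)C(C)(C)C)CC(=O)N(C)OC | intermediate
11 | 2-[(2S,3R)-2-{[(TBS)oxy]methyl}-3-{(2S)-2-[(TBS)oxy]-3-methylbut-3-en-1-yl}oxiran-2-yl]acetaldehyde | C=C(C)[C@@H](O[Si](C)(C)C(C)(C)C)C[C@H]1O[C@]1(CO[Si](C)(C)C(C)(C)C)CC=O | intermediate
12 | (2R)-but-3-ene-1,2-diol | OC[C@H](O)C=C | starting material
13 | (2R)-1,2-bis[(tert-butyldimethylsilyl)oxy]but-3-ene | CC(C)(C)[Si](C)(C)OC[C@H](O[Si](C)(C)C(C)(C)C)C=C | intermediate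
14 | (2R)-2-[(tert-butyldimethylsilyl)oxy]but-3-en-1-ol | OC[C@H](O[Si](C)(C)C(C)(C)C)C=C | intermediate
15 | (2R)-2-[(tert-butyldimethylsilyl)oxy]but-3-enal | O=C[C@H](O[Si](C)(C)C(C)(C)C)C=C | intermediate
16 | methyl propiolate | C#CC(=O)OC | starting material
17 | methyl 2-(diisobutylalumanyl)prop-2-enoate | C=C(C(=O)OC)[Al](CC(C)C)CC(C)C | intermediate
18 | methyl (3RS,4R)-4-[(TBS)oxy]-3-hydroxy-2-methylidenehex-5-enoate (C3 epimers) | C=C(C(=O)OC)C(O)[C@H](O[Si](C)(C)C(C)(C)C)C=C | intermediate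
19 | methyl (2Z,4R)-2-(bromomethyl)-4-[(TBS)oxy]hexa-2,5-dienoate | COC(=O)/C(CBr)=C/[C@H](O[Si](C)(C)C(C)(C)C)C=C | intermediate
20 | Barbier adduct, methyl ester with free 8-OH and 3-, 6-, 14-OTBS (germacrane centres 1R,3S,6R,7R,8R,10S) | C=C(C(=O)OC)[C@@H]([C@H](O[Si](C)(C)C(C)(C)C)C=C)[C@H](O)C[C@@]1(CO[Si](C)(C)C(C)(C)C)O[C@@H]1C[C@H](O[Si](C)(C)C(C)(C)C)C(C)=C | intermediate
21 | (2R)-2-methylbutanoic acid | CC[C@@H](C)C(=O)O | starting material
22 | 8-O-[(2R)-2-methylbutanoyl] ester of 20 | C=C(C(=O)OC)[C@@H]([C@H](O[Si](C)(C)C(C)(C)C)C=C)[C@H](OC(=O)[C@H](C)CC)C[C@@]1(CO[Si](C)(C)C(C)(C)C)O[C@@H]1C[C@H](O[Si](C)(C)C(C)(C)C)C(C)=C | intermediate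
23 | tris-desilylated 22, triol methyl ester (same geometry; C7 is formally S here through a CIP priority change) | C=C(C(=O)OC)[C@@H]([C@H](O)C=C)[C@H](OC(=O)[C@H](C)CC)C[C@@]1(CO)O[C@@H]1C[C@H](O)C(C)=C | intermediate
24 | (1R)-1-[(2R,3R)-2-ethenyl-4-methylidene-5-oxooxolan-3-yl]-2-[(2S,3R)-2-(hydroxymethyl)-3-[(2S)-2-hydroxy-3-methylbut-3-en-1-yl]oxiran-2-yl]ethyl (2R)-2-methylbutanoate | C=C1C(=O)O[C@H](C=C)[C@H]1[C@H](OC(=O)[C@H](C)CC)C[C@@]2(CO)O[C@@H]2C[C@H](O)C(C)=C | intermediate
25 | CNP0356520.1, (1R,3S,6R,7R,8R,10S)-1,10-epoxy-3,14-dihydroxy-8-[(2R)-2-methylbutanoyloxy]germacra-4Z,11(13)-dien-12,6-olide | C=C1C(=O)O[C@@H]2/C=C(/C)[C@@H](O)C[C@H]3O[C@]3(CO)C[C@@H](OC(=O)[C@H](C)CC)[C@@H]12 | target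

**Step count**
Total: 17 steps. Longest linear sequence: 11 steps (1, 3–8, 14–17; equally 2–8, 14–17), which is 11/17 ≈ 0.65 of the total.

**Three steps most likely to fail, with fallbacks**

Step 17 (macrocyclic RCM). The strained ten-membered ring with a trisubstituted olefin, a trans-epoxide and a trans-fused lactone may give oligomers, no closure or the wrong olefin geometry. The fallback sets out from 22 and comes back at 25. The three silyl groups are removed with HF·pyridine/pyridine in THF at 0 °C, where no alkoxide forms and the open-chain triol methyl ester 23 can be isolated. Ring-closing metathesis is then run on this more flexible substrate, which has both allylic hydroxyls free and no lactone ring strain in the closing transition state, to give the ten-membered carbocycle methyl (1R,3S,6R,7S,8R,10S)-1,10-epoxy-3,6,14-trihydroxy-8-[(2R)-2-methylbutanoyloxy]germacra-4Z,11(13)-dien-12-oate F5. The γ-lactone is closed last, on the ring where 6-OH and C12 are held together, by neutral distannoxane-catalysed transesterification in toluene at 60 °C, giving 25.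

Step 14 (Barbier union). The face selectivity at C7 relative to the OTBS group is predicted, not proven; the allylindium could scramble its geometry or eliminate the silyloxy group; and the β,γ-epoxy aldehyde 11 is labile in water. The fallback sets out from 18 and comes back at 20. Alcohol 18 is acetylated (Ac2O, pyridine, DMAP) to methyl (3RS,4R)-3-acetoxy-4-[(tert-butyldimethylsilyl)oxy]-2-methylidenehex-5-enoate F1. Palladium-catalysed borylation (B2pin2, Pd2(dba)3) with allylic transposition gives the configurationally fixed allylboronate methyl (2E,4R)-4-[(tert-butyldimethylsilyl)oxy]-2-[(4,4,5,5-tetramethyl-1,3,2-dioxaborolan-2-yl)methyl]hexa-2,5-dienoate F2, with the boryl-methyl group cis to C6 as in 19. Thermal allylboration of 11 in dry toluene goes through the same closed chair but without water, free metal or metallotropic shift; triethanolamine work-up gives 20.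

Step 16 (global desilylation and lactonisation). Fluoride could trigger 8→6 acyl migration, Payne-type epoxide scrambling, or leave the methyl ester unclosed. The fallback sets out from 22 and comes back at 24. The methyl ester is hydrolysed chemoselectively with Me3SnOH (1,2-dichloroethane, 70 °C) to the tris-silylated acid (3R,4R)-3-{(1R)-1-[(tert-butyldimethylsilyl)oxy]prop-2-en-1-yl}-2-methylidene-4-{[(2R)-2-methylbutanoyl]oxy}-5-[(2S,3R)-2-{[(tert-butyldimethylsilyl)oxy]methyl}-3-{(2S)-2-[(tert-butyldimethylsilyl)oxy]-3-methylbut-3-en-1-yl}oxiran-2-yl]pentanoic acid F3. HF·pyridine/pyridine then gives the triol acid (3S,4R)-3-[(1R)-1-hydroxyprop-2-en-1-yl]-5-[(2S,3R)-2-(hydroxymethyl)-3-[(2S)-2-hydroxy-3-methylbut-3-en-1-yl]oxiran-2-yl]-2-methylidene-4-{[(2R)-2-methylbutanoyl]oxy}pentanoic acid F4. As a γ-hydroxy acid it lactonises under these weakly acidic, alkoxide-free conditions (EDC if needed) to 24.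

**Further compounds**
F1 | step 14 | methyl (3RS,4R)-3-acetoxy-4-[(tert-butyldimethylsilyl)oxy]-2-methylidenehex-5-enoate | C=C(C(=O)OC)C(OC(C)=O)[C@H](O[Si](C)(C)C(C)(C)C)C=C
F2 | step 14 | methyl (2E,4R)-4-[(tert-butyldimethylsilyl)oxy]-2-[(4,4,5,5-tetramethyl-1,3,2-dioxaborolan-2-yl)methyl]hexa-2,5-dienoate | COC(=O)/C(CB1OC(C)(C)C(C)(C)O1)=C/[C@H](O[Si](C)(C)C(C)(C)C)C=C
F3 | step 16 | tris-TBS carboxylic acid corresponding to 22 | C=C(C(=O)O)[C@@H]([C@H](O[Si](C)(C)C(C)(C)C)C=C)[C@H](OC(=O)[C@H](C)CC)C[C@@]1(CO[Si](C)(C)C(C)(C)C)O[C@@H]1C[C@H](O[Si](C)(C)C(C)(C)C)C(C)=C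
F4 | step 16 | triol carboxylic acid corresponding to 23 | C=C(C(=O)O)[C@@H]([C@H](O)C=C)[C@H](OC(=O)[C@H](C)CC)C[C@@]1(CO)O[C@@H]1C[C@H](O)C(C)=C
F5 | step 17 | methyl (1R,3S,6R,7S,8R,10S)-1,10-epoxy-3,6,14-trihydroxy-8-[(2R)-2-methylbutanoyloxy]germacra-4Z,11(13)-dien-12-oate | C=C(C(=O)OC)[C@H]1[C@H](O)/C=C(/C)[C@@H](O)C[C@H]2O[C@]2(CO)C[C@H]1OC(=O)[C@H](C)CC
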